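**Assumption:** the lactol carbon is the only stereocentre and is (R) by CIP. As a hemiacetal it can epimerise by ring opening in protic, acidic or basic media, so it is carried as a configurationally stable acetal, released in the last step under neutral aprotic conditions, and the product is isolated and stored as a solid.

Compounds 1, 5 and 12 are catalogue compounds. Ring A is the methoxy-bearing ring (C-1 carries the ester carbonyl); ring B is the ring fused to the hydroxyphthalide; ring B precursors use phthalide numbering.

## Retrosynthetic overview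

1. Target ⇐ neutral hydrogenolysis of a ring A benzyl ether and of an (S)-1-phenylethyl acetal that holds the lactol carbon as (R).
2. Seven-membered ring ⇐ the diaryl ether bond is made last, by intramolecular oxidative phenol C–O coupling of a depside (ring A 2-OH onto the carbon para to the ring B phenol), as the depsidone ring is closed in lichens.
3. Depside ⇐ ester between a ring A salicylic acid and the 5-OH of a ring B 5,7-dihydroxyphthalide acetal.
4. Ring B hydroxyphthalide ⇐ ring–chain closure of an o-formylbenzoic acid made by directed ortho-carboxylation of 3,5-dimethoxy-4-methylbenzaldehyde; ring A acid ⇐ 2,3,4-trimethoxy-6-methylbenzaldehyde.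
5. Ring order: lactol (phthalide) ring first, central seven-membered ring last (ester bond, then ether bond).

## Route

Step 1
Reactants: 1 2,3,4-trimethoxy-6-methylbenzaldehyde
Product: 2 2,3-dihydroxy-4-methoxy-6-methylbenzaldehyde
Conditions: BCl3 (2.5 equiv), CH2Cl2, 0 °C to rt; H2O
Reagents that add atoms: none
Why: BCl3 chelated between the formyl oxygen and the 2-methoxy oxygen cleaves that ether first, and boron bound to the new 2-oxygen then reaches only the neighbouring 3-methoxy group, so the 4-methoxy group survives (chelation-controlled Lewis-acid O-demethylation).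

Step 2
Reactants: 2 2,3-dihydroxy-4-methoxy-6-methylbenzaldehyde
Product: 3 3-(benzyloxy)-2-hydroxy-4-methoxy-6-methylbenzaldehyde
Conditions: NaH (2.2 equiv), DMSO, rt; BnBr (1.0 equiv); aq. HCl
Reagents that add atoms: benzyl bromide, BrCc1ccccc1
Why: With both phenols deprotonated the 2-oxygen is delocalised into the formyl group, so the 3-oxygen is the more nucleophilic one and takes the single equivalent of benzyl bromide (regioselective Williamson etherification).

Step 3
Reactants: 3 3-(benzyloxy)-2-hydroxy-4-methoxy-6-methylbenzaldehyde
Product: 4 3-(benzyloxy)-2-hydroxy-4-methoxy-6-methylbenzoic acid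
Conditions: NaClO2, NaH2PO4, 2-methyl-2-butene, t-BuOH–H2O, rt
Reagents that add atoms: sodium chlorite, [Na+].[O-]Cl=O
Why: Pinnick oxidation converts the hindered, chelated aryl aldehyde to the acid without touching the benzyl ether, and the alkene scavenger removes HOCl before it can chlorinate the electron-rich ring.

Step 4
Reactants: 5 3,5-dimethoxy-4-methylbenzaldehyde
Product: 10 rac-3-hydroxy-5,7-dimethoxy-6-methylisobenzofuran-1(3H)-one, via lithium amino alkoxide 6 (not isolated), via ortho-lithiated amino alkoxide 7 (not isolated), via dilithium carboxylate 8 (not isolated), via ring-open formyl acid 9 (not isolated)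
Conditions: Me2NCH2CH2NHMe, n-BuLi, THF, −20 °C; n-BuLi (3 equiv), −20 °C; CO2, −78 °C to rt; aq. HCl
Reagents that add atoms: carbon dioxide, O=C=O
Why: Comins α-amino alkoxide directed ortho-lithiation, in which the lithium aminal and the flanking methoxy group together direct n-BuLi to C-2 (C-2 and C-6 are equivalent), CO2 traps the aryllithium, and acid work-up frees the aldehyde, which closes onto the new ortho carboxyl group by ring–chain tautomerism to the lactol (racemic at this stage).

Step 5
Reactants: 10 rac-3-hydroxy-5,7-dimethoxy-6-methylisobenzofuran-1(3H)-one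
Product: 11 rac-3,5,7-trihydroxy-6-methylisobenzofuran-1(3H)-one
Conditions: BBr3 (4 equiv), CH2Cl2, −78 °C to rt; H2O
Reagents that add atoms: none
Why: BBr3 cleaves both aryl methyl ethers (Lewis-acid O-demethylation) and the lactol is restored on aqueous work-up.

Step 6
Reactants: 11 rac-3,5,7-trihydroxy-6-methylisobenzofuran-1(3H)-one; 12 (S)-1-phenylethanol (3 equiv)
Product: 14 (3R)-5,7-dihydroxy-6-methyl-3-[(1S)-1-phenylethoxy]isobenzofuran-1(3H)-one, via C-3 epimeric acetal mixture 13 (not isolated)
Conditions: PPTS (10 mol%), 4 Å MS, toluene–THF, 70 °C; SiO2 separation of the C-3 epimers; (3S)-rich fraction returned to PPTS, toluene–THF, 70 °C and separated again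
Reagents that add atoms: none
Why: Acid-catalysed pseudo-ester (lactol acetal) formation through the C-3 oxocarbenium ion gives the epimer mixture 13 under thermodynamic control, the (3R)-epimer 14 is taken from it by chromatography or crystallisation and the (3S)-rich remainder is re-equilibrated through the same cation under the same conditions, so the lactol stereocentre is fixed here as a stable acetal (resolution through a covalent chiral auxiliary that also protects the lactol, with recycling of the unwanted epimer).

Step 7
Reactants: 4 3-(benzyloxy)-2-hydroxy-4-methoxy-6-methylbenzoic acid; 14 (3R)-5,7-dihydroxy-6-methyl-3-[(1S)-1-phenylethoxy]isobenzofuran-1(3H)-one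
Product: 15 (3R)-7-hydroxy-6-methyl-1-oxo-3-[(1S)-1-phenylethoxy]-1,3-dihydroisobenzofuran-5-yl 3-(benzyloxy)-2-hydroxy-4-methoxy-6-methylbenzoate (the depside)
Conditions: DCC, DMAP (10 mol%), CH2Cl2, 0 °C to rt
Reagents that add atoms: none
Why: Steglich esterification in which the 5-OH of 14, para to the lactone carbonyl and not hydrogen-bonded, is acylated in preference to the chelated 7-OH and to the chelated 2-OH of 4 (the usual depside selectivity), under neutral conditions that leave the acetal centre untouched.

Step 8
Reactants: 15 the depside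
Product: 17 ring A 3-O-benzyl ether (R)-lactol (1S)-1-phenylethyl acetal of the target depsidone, via cyclohexadienone tautomer 16 (not isolated)
Conditions: activated MnO2 (15 equiv), CHCl3 (1 mM), rt, dark
Reagents that add atoms: none
Why: Intramolecular oxidative phenol C–O coupling as in depside-to-depsidone biosynthesis, a reaction type known with MnO2 for chlorinated depsides: one-electron oxidation of both chelated phenols lets the ring A oxygen radical pair with the carbon para to the ring B phenol (the only productive position the ester tether allows, giving the seven-membered ring), and dienone 16 re-aromatises by tautomerisation; no stereocentre is formed and the acetal is inert to MnO2.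

Step 9
Reactants: 17 ring A 3-O-benzyl ether (R)-lactol (1S)-1-phenylethyl acetal of the target depsidone
Product: 18 target, (R)-menegazziaic acid
Conditions: H2 (1 atm), Pd/C, EtOAc, 0 °C to rt; filter, concentrate cold, crystallise
Reagents that add atoms: none
Why: Catalytic hydrogenolysis cleaves the aryl benzyl ether and the O–CH(CH3)Ph bond at the unhindered phenyl-bearing carbon, whereas the two C–O bonds at the acetal carbon sit on a fully substituted arene that binds poorly to Pd and are not broken, so the lactol is released with its (R)-configuration under neutral aprotic conditions.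

## Compound list

1 | 2,3,4-trimethoxy-6-methylbenzaldehyde | COc1cc(C)c(C=O)c(OC)c1OC | starting material
2 | 2,3-dihydroxy-4-methoxy-6-methylbenzaldehyde | COc1cc(C)c(C=O)c(O)c1O | intermediate
3 | 3-(benzyloxy)-2-hydroxy-4-methoxy-6-methylbenzaldehyde | COc1cc(C)c(C=O)c(O)c1OCc1ccccc1 | intermediate
4 | 3-(benzyloxy)-2-hydroxy-4-methoxy-6-methylbenzoic acid | COc1cc(C)c(C(=O)O)c(O)c1OCc1ccccc1 | intermediate
5 | 3,5-dimethoxy-4-methylbenzaldehyde | COc1cc(C=O)cc(OC)c1C | starting material
6 | lithium α-amino alkoxide from 5 and lithium N,N,N'-trimethylethylenediamide (racemic aminal carbon) | [Li+].COc1cc(C([O-])N(C)CCN(C)C)cc(OC)c1C | intermediate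
7 | 2-lithio derivative of 6 (racemic) | [Li+].COc1cc(C([O-])N(C)CCN(C)C)c([Li])c(OC)c1C | intermediate
8 | dilithium salt of the 2-carboxylated α-amino alkoxide (racemic) | [Li+].[Li+].COc1cc(C([O-])N(C)CCN(C)C)c(C(=O)[O-])c(OC)c1C | intermediate
9 | 6-formyl-2,4-dimethoxy-3-methylbenzoic acid | COc1cc(C=O)c(C(=O)O)c(OC)c1C | intermediate
10 | rac-3-hydroxy-5,7-dimethoxy-6-methylisobenzofuran-1(3H)-one | COc1cc2c(c(OC)c1C)C(=O)OC2O | intermediate
11 | rac-3,5,7-trihydroxy-6-methylisobenzofuran-1(3H)-one | Cc1c(O)cc2c(c1O)C(=O)OC2O | intermediate
12 | (S)-1-phenylethanol | C[C@H](O)c1ccccc1 | starting material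
13 | 5,7-dihydroxy-6-methyl-3-[(1S)-1-phenylethoxy]isobenzofuran-1(3H)-one as the equilibrating mixture of its C-3 epimers (C-3 undefined, auxiliary carbon S) | Cc1c(O)cc2c(c1O)C(=O)OC2O[C@@H](C)c1ccccc1 | intermediate
14 | (3R)-5,7-dihydroxy-6-methyl-3-[(1S)-1-phenylethoxy]isobenzofuran-1(3H)-one | Cc1c(O)cc2c(c1O)C(=O)O[C@H]2O[C@@H](C)c1ccccc1 | intermediate
15 | depside: (3R)-7-hydroxy-6-methyl-1-oxo-3-[(1S)-1-phenylethoxy]-1,3-dihydroisobenzofuran-5-yl 3-(benzyloxy)-2-hydroxy-4-methoxy-6-methylbenzoate | COc1cc(C)c(C(=O)Oc2cc3c(c(O)c2C)C(=O)O[C@H]3O[C@@H](C)c2ccccc2)c(O)c1OCc1ccccc1 | intermediate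
16 | cyclohexadienone tautomer of 17: ring B ketone at the former phenol carbon, sp3 CH–OAr at the coupling carbon (configuration there undefined, lost on tautomerisation), acetal carbon (R), auxiliary (S) | COc1cc(C)c2c(c1OCc1ccccc1)OC1C(=C(C)C(=O)C3=C1[C@H](O[C@@H](C)c1ccccc1)OC3=O)OC2=O | intermediate
17 | protected depsidone: target with the ring A 3-OH as benzyl ether and the (R)-lactol OH as (1S)-1-phenylethyl ether | COc1cc(C)c2c(c1OCc1ccccc1)Oc1c(c(C)c(O)c3c1[C@H](O[C@@H](C)c1ccccc1)OC3=O)OC2=O | intermediate
18 | (R)-menegazziaic acid: depsidone with ring A 3-hydroxy-4-methoxy-6-methyl and ring B 2'-hydroxy-3'-methyl fused to an (R)-3-hydroxyphthalide | COc1cc(C)c2c(c1O)Oc1c(c(C)c(O)c3c1[C@H](O)OC3=O)OC2=O | target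

## Step count

Total: 9 steps. Longest linear sequence: 6 steps (steps 4, 5, 6, 7, 8, 9; the ring A branch, steps 1, 2, 3, 7, 8, 9, is equally long).

## Three steps most likely to fail, with fallbacks

**Step 8 (oxidative C–O coupling).** Both phenols are chelated and hard to oxidise, ring A has a free para position, and the product is a hydroquinone mono-aryl ether that can over-oxidise. The fallback replaces the oxidative coupling by a halide-based ether closure. It sets out from 14 (with 4) and comes back at 17. Compound 14 is brominated with NBS in MeCN at 0 °C at C-4, the only free ring position, to give (3R)-4-bromo-5,7-dihydroxy-6-methyl-3-[(1S)-1-phenylethoxy]isobenzofuran-1(3H)-one F1. Its 5-OH is esterified with acid 4 (DCC, DMAP, CH2Cl2) to give the bromo depside F2. The diaryl ether is then closed by intramolecular Ullmann coupling (CuCl, 2,2,6,6-tetramethylheptane-3,5-dione, Cs2CO3, NMP, 100 °C) to give 17.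

**Step 9 (final hydrogenolysis).** The secondary benzylic acetal ether may cleave slowly, the phthalide C–O bonds could be reduced on prolonged exposure, and the freed lactol can epimerise if traces of acid or base are present. The fallback sets out from 17 and comes back at 18. Hydrogenolysis is stopped once the fast aryl benzyl ether cleavage is complete (Pd/C, EtOAc, short reaction time) to give the (1S)-1-phenylethyl acetal of the target F3. The auxiliary is then removed by Lewis-acid ionisation toward the stabilised 1-phenylethyl cation (BCl3, pentamethylbenzene as cation trap, CH2Cl2, −78 °C, cold neutral quench). This breaks the O–CH(CH3)Ph bond and not the acetal C–O bond, so C-3 keeps its configuration and 18 results.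

**Step 6 (chiral acetal formation and epimer separation).** The secondary benzylic alcohol may ionise and C-alkylate the free resorcinol ring, and the two epimers may separate poorly with the phenols free. The fallback sets out from 11 (with 12) and comes back at 14. Compound 11 is peracetylated (Ac2O, pyridine) to rac-3,5,7-triacetoxy-6-methylisobenzofuran-1(3H)-one F4. The 3-acetate is exchanged in a glycosylation-type reaction (TMSOTf cat., 12, CH2Cl2, −40 °C) to give 5,7-diacetoxy-6-methyl-3-[(1S)-1-phenylethoxy]isobenzofuran-1(3H)-one as its C-3 epimer mixture F5. The less polar, non-phenolic epimers are separated on SiO2 to give (3R)-5,7-diacetoxy-6-methyl-3-[(1S)-1-phenylethoxy]isobenzofuran-1(3H)-one F6, and the (3S)-rich remainder is re-equilibrated with catalytic TMSOTf and separated again. The two aryl acetates are then removed by aminolysis (n-PrNH2, THF, 0 °C) to give 14.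

## Further compounds

F1 | step 8 | (3R)-4-bromo-5,7-dihydroxy-6-methyl-3-[(1S)-1-phenylethoxy]isobenzofuran-1(3H)-one | Cc1c(O)c(Br)c2c(c1O)C(=O)O[C@H]2O[C@@H](C)c1ccccc1
F2 | step 8 | (3R)-4-bromo-7-hydroxy-6-methyl-1-oxo-3-[(1S)-1-phenylethoxy]-1,3-dihydroisobenzofuran-5-yl 3-(benzyloxy)-2-hydroxy-4-methoxy-6-methylbenzoate | COc1cc(C)c(C(=O)Oc2c(Br)c3c(c(O)c2C)C(=O)O[C@H]3O[C@@H](C)c2ccccc2)c(O)c1OCc1ccccc1
F3 | step 9 | (R)-lactol (1S)-1-phenylethyl acetal of the target (ring A 3-OH free) | COc1cc(C)c2c(c1O)Oc1c(c(C)c(O)c3c1[C@H](O[C@@H](C)c1ccccc1)OC3=O)OC2=O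
F4 | step 6 | rac-3,5,7-triacetoxy-6-methylisobenzofuran-1(3H)-one | Cc1c(OC(C)=O)cc2c(c1OC(C)=O)C(=O)OC2OC(C)=O
F5 | step 6 | 5,7-diacetoxy-6-methyl-3-[(1S)-1-phenylethoxy]isobenzofuran-1(3H)-one as the mixture of its C-3 epimers | Cc1c(OC(C)=O)cc2c(c1OC(C)=O)C(=O)OC2O[C@@H](C)c1ccccc1
F6 | step 6 | (3R)-5,7-diacetoxy-6-methyl-3-[(1S)-1-phenylethoxy]isobenzofuran-1(3H)-one | Cc1c(OC(C)=O)cc2c(c1OC(C)=O)C(=O)O[C@H]2O[C@@H](C)c1ccccc1
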